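## Structural features

- The target is an achiral, linear hexamer of six benzene rings (A to F) joined by five diaryl ether oxygens. Ring A is a 2,4,6-trihydroxyphenoxy group, rings B to E are 3,5-dihydroxy-1,4-phenylenedioxy units, and ring F is a 3,4,5-trihydroxyphenyl group.
- Every ether oxygen lies between a carbon flanked by two oxygen-bearing carbons (on the ring nearer to A) and a carbon flanked by two CH groups (on the ring nearer to F). All five linkages therefore have the same sense and are di-ortho-hindered on one side.
- There are no stereocentres, so nothing has to be set or protected against epimerisation.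
- The fourteen free phenols on tetra-oxygenated rings make the final compound very prone to oxidation, above all as phenoxides. The hydroxyls should be unmasked in the last step and handled without oxygen.
- The real difficulty is to make five hindered, electron-rich aryl–oxygen bonds between almost identical units with exactly defined length, without self-condensation of bifunctional monomers.
- The key step uses ring B. C3, C4 and C5 carry oxygen (aryloxy on C4) and map onto a 2-aryloxycyclohexane-1,3-dione. C1 carries the ring-A oxygen and maps onto the beta carbon of an aryloxy ynoate. C2 comes from the CH terminus of the derived diene, and C6 from the ester-bearing alkyne carbon, whose ester is removed afterwards.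

## Logic of the disconnections

**25 to 24.** The twelve O–CH3 bonds are cut last in the forward sense. Methyl ethers are the only protection present on purchasable units, and they survive copper catalysis, organolithium, 160 °C and hot alkali. The gain is that every earlier intermediate is a robust, chromatographable ether. The demand is exhaustive cleavage with BBr3 that leaves the diaryl ethers intact, with an oxygen-free acidic work-up.

**24 to 21.** The C6–CO2Me bond of ring B and the two O–Si bonds are restored. The ester is the activating group of the dienophile, and it ends on a carbon with oxygen at both ortho positions and the para position, the best site for protodecarboxylation. Desilylation, saponification and decarboxylation are merged into one operation at the methyl ether stage, where nothing else is sensitive to base. The demand is hydrolysis of a di-ortho-substituted benzoate.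

**21 to 14 and 19.** Ring B is cut at C1–C2 and C5–C6, and a two-carbon bridge is added back on the diene side. This is the most convergent cut, because ring B is the junction between a one-ring fragment and a four-ring fragment; the two aryl–oxygen bonds around ring B that an iterative coupling would have to make are then formed earlier on non-aromatic carbon, in the carbenoid insertion and the dichlorovinyl ether formation. An atom-by-atom check of the mapping (diene CH terminus to the aryloxy alkyne carbon, silyloxy terminus to the ester carbon, loss of the CH2–CH2 bridge) reproduces 21 exactly, so no structure needs correction. The demand is regiocontrol, and tolerance of a donor-substituted dienophile and of silyl enol ethers to prolonged heating.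

**14 to 12.** Two O–Si bonds are cut. Because 12 is symmetric, enolisation towards either methylene gives the same diene, so the step poses no regiochemical question.

**12 to 9 and 11; 11 to 10.** The C2–O bond of the dione is cut to a phenol and a carbenoid precursor. This puts the hindered tetramer on the dione through its unhindered, unflanked phenol. The diazo group is installed with p-ABSA, a sulfonyl azide of low shock sensitivity, on a compound that is stabilised by two carbonyl groups.

**9 to 7.** The phenolic C–O bond of ring C is traced back to a C–CHO bond. An unflanked hydroxyl could not be carried through copper couplings, and the aldehyde makes the ring-C unit (6) a halide-free nucleophile. That removes one halide-selectivity problem and one halogen exchange.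

**7 to 5 and 6; 5 to 4 and 2; 4 to 3; 3 to 1 and 2.** The three diaryl ether C–O bonds are cut one at a time from the ring-C end. A bromophenol coupled with an aryl bromide could self-condense. Each coupling that uses 2 is therefore run against an aryl iodide (1 purchased, 4 by halogen exchange), so that the C–Br bond para to a phenoxide stays untouched. The price is one extra exchange step.

**19 to 16 to 15.** The C(sp)–CO2Me bond and then the alkyne are cut back to a dichlorovinyl ether, made from the phenol and trichloroethylene. The ring-A oxygen never has to be attached to an aromatic carbon of ring B.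

## Other disconnections considered

**Alternative 1:** oxidative decarboxylative oligomerisation.
- Cut and key step: all five diaryl ether bonds are cut at once. Laccase and O2 would oxidise one starter, 4-benzyloxy-2,6-dimethoxyphenol A1, and five units of syringic acid A2 to phenoxyl radicals. Oxygen-to-para-carbon coupling with loss of CO2 would give hexamer A3 (benzyl ether on ring A, free phenol on ring F).
- In favour: the flanked oxygen attacks the only open para position, so the sense of each linkage is correct by construction. On regiochemistry it is the equal of the chosen plan. On step economy it is clearly better: one oligomerisation and one global dealkylation would reach 25.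
- Against: chain length is statistical. A3 still carries a free phenol and can grow on. Chains can also start from A2 instead of A1. Quinone-ketal redistribution, typical of phenylene oxide formation, would scramble lengths. A3 would have to be separated from homologues differing by one unit.
- Comparison: the chosen plan is longer, but it gives a single hexamer because each ring is introduced in a separate, countable step. The alternative trades that certainty for brevity.

**Alternative 2:** cyclobutenone–vinylstannane benzannulation of ring F.
- Cut and key step: two C–C bonds of ring F are cut. PdCl2(PhCN)2 with tri(2-furyl)phosphine would couple racemic 4-chloro-2,3-diisopropoxycyclobut-2-en-1-one A4 with the 1-aryloxyvinylstannane A5 of the A-to-E pentamer. On warming, ring opening to a dienylketene and six-electron electrocyclisation would give phenol A6.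
- In favour: the substitution pattern of the new ring is fixed by connectivity, not by orbital polarisation. On this point it is better than the chosen key step. It also runs at lower temperature and leaves no carbon to excise.
- Against: it builds the terminal ring F, which can be bought fully oxygenated (as 1). It still needs the A-to-E pentamer, which means four hindered ether couplings against three in the chosen route. It also needs conversion of a flanked phenol into a 1-aryloxyvinylstannane, an organotin reagent and a sensitive chlorocyclobutenone.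
- Comparison: mechanistically at least as secure as the chosen plan, but less convergent and longer, because the ring it constructs is the one that needs no construction.

**Alternative 3:** twelvefold Baeyer–Villiger oxidation.
- Cut and key step: the twelve flanking aryl C–O bonds are traced back to formyl groups. A peracid would convert dodecaaldehyde A7 into dodecaformate A8 by aryl migration.
- In favour: the formyl groups would activate fluoro-isophthalaldehyde units for metal-free ether formation by nucleophilic aromatic substitution. The end game (formate methanolysis, hydrogenolysis of two benzyl ethers) is much milder than a twelvefold BBr3 demethylation. On this point it is better than the chosen plan.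
- Against: each ring carries a second electron-withdrawing formyl group, which lowers aryl migratory aptitude and invites hydride migration to carboxylic acids. Twelve successive oxidations must all take the right course. Any formate that hydrolyses early exposes a phenol to peracid. Making A7 needs an iterative, protected sequence of about two steps per ring.
- Comparison: similar or greater step count than the chosen plan, with the main risk multiplied twelve times in one flask instead of concentrated in one ring-forming step.

Key step: step 11

Remarks on the chemistry: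
- Ar4 denotes the four-ring aryl group 4-{3,5-dimethoxy-4-[3,5-dimethoxy-4-(3,4,5-trimethoxyphenoxy)phenoxy]phenoxy}-3,5-dimethoxyphenyl (rings C to F, bonded through the unflanked carbon of ring C).
- Compound 12 is drawn as the diketone but should exist mainly as its enol.
- Compounds 1, 2, 6, 10 and 15 are assumed to be purchasable.

## Route

Step 1
Reactants: 1 5-iodo-1,2,3-trimethoxybenzene; 2 4-bromo-2,6-dimethoxyphenol
Product: 3 5-(4-bromo-2,6-dimethoxyphenoxy)-1,2,3-trimethoxybenzene
Conditions: CuI (10 mol %), picolinic acid (20 mol %), K3PO4, DMSO, 80 °C, Ar; 1 in slight excess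
Reagents that add atoms: none
Why: Ullmann-type diaryl ether synthesis catalysed by monovalent copper, with a ligand that tolerates di-ortho-substituted phenols. The C–I bond of 1 should react well ahead of the C–Br bond of 2, which is further deactivated by its para phenoxide oxygen; with 1 in excess no phenoxide remains to attack 3.

Step 2
Reactants: 3 5-(4-bromo-2,6-dimethoxyphenoxy)-1,2,3-trimethoxybenzene
Product: 4 5-(4-iodo-2,6-dimethoxyphenoxy)-1,2,3-trimethoxybenzene
Conditions: CuI (10 mol %), trans-N,N'-dimethylcyclohexane-1,2-diamine (20 mol %), NaI, 1,4-dioxane, 110 °C, Ar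
Reagents that add atoms: sodium iodide, [Na+].[I-]
Why: Aromatic Finkelstein halogen exchange; precipitation of NaBr from dioxane should drive the equilibrium, and methyl and diaryl ethers are inert.

Step 3
Reactants: 4 5-(4-iodo-2,6-dimethoxyphenoxy)-1,2,3-trimethoxybenzene; 2 4-bromo-2,6-dimethoxyphenol
Product: 5 5-[4-(4-bromo-2,6-dimethoxyphenoxy)-2,6-dimethoxyphenoxy]-1,2,3-trimethoxybenzene
Conditions: CuI (10 mol %), picolinic acid (20 mol %), K3PO4, DMSO, 80 °C, Ar; 2 as limiting reagent
Reagents that add atoms: none
Why: Same Ullmann coupling and the same iodide-over-bromide selectivity as in step 1. Keeping 2 limiting and the temperature moderate should prevent the product bromide 5 from coupling further.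

Step 4
Reactants: 5 5-[4-(4-bromo-2,6-dimethoxyphenoxy)-2,6-dimethoxyphenoxy]-1,2,3-trimethoxybenzene; 6 4-hydroxy-3,5-dimethoxybenzaldehyde (syringaldehyde)
Product: 7 4-{3,5-dimethoxy-4-[3,5-dimethoxy-4-(3,4,5-trimethoxyphenoxy)phenoxy]phenoxy}-3,5-dimethoxybenzaldehyde
Conditions: CuI (20 mol %), picolinic acid (40 mol %), K3PO4, DMSO, 110 °C, Ar; 6 (2 equiv)
Reagents that add atoms: none
Why: Ullmann coupling of an aryl bromide with a hindered phenol. Because 6 carries no halide, a higher temperature and an excess of the phenol can be used to offset the lower nucleophilicity caused by the para formyl group.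

Step 5
Reactants: 7 4-{3,5-dimethoxy-4-[3,5-dimethoxy-4-(3,4,5-trimethoxyphenoxy)phenoxy]phenoxy}-3,5-dimethoxybenzaldehyde
Product: 9 4-{3,5-dimethoxy-4-[3,5-dimethoxy-4-(3,4,5-trimethoxyphenoxy)phenoxy]phenoxy}-3,5-dimethoxyphenol (Ar4–OH), via aryl formate 8 (not isolated)
Conditions: mCPBA, CH2Cl2, 0 °C to rt; aq. Na2SO3 wash; then K2CO3 (cat.), MeOH, rt
Reagents that add atoms: 3-chloroperoxybenzoic acid (mCPBA), OOC(=O)c1cccc(Cl)c1
Why: Baeyer–Villiger (Dakin-type) oxidation; the trioxygenated aryl group should migrate in preference to hydride to give formate 8, which mild methanolysis cleaves. The peracid is destroyed before the phenol is liberated.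

Step 6
Reactants: 10 cyclohexane-1,3-dione
Product: 11 2-diazocyclohexane-1,3-dione
Conditions: 4-acetamidobenzenesulfonyl azide (p-ABSA), Et3N, MeCN, 0 °C to rt
Reagents that add atoms: 4-acetamidobenzenesulfonyl azide, CC(=O)Nc1ccc(cc1)S(=O)(=O)N=[N+]=[N-]
Why: Regitz diazo transfer to an active methylene. The reagent is a sulfonyl azide of low shock sensitivity, and the product is stabilised by two acyl groups and is used without heating or distillation.

Step 7
Reactants: 9 Ar4–OH; 11 2-diazocyclohexane-1,3-dione
Product: 12 2-(Ar4-oxy)cyclohexane-1,3-dione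
Conditions: Rh2(OAc)4 (2 mol %), 1,2-dichloroethane, 70 °C, slow addition of 11 (1.5 equiv)
Reagents that add atoms: none
Why: Rhodium-carbenoid O–H insertion; the electrophilic carbenoid from 11 should be captured by the unhindered phenolic oxygen (oxonium ylide, then proton transfer). Slow addition keeps the carbenoid concentration low, and the acidic enol product can be separated by base extraction.

Step 8
Reactants: 12 2-(Ar4-oxy)cyclohexane-1,3-dione
Product: 14 2-(Ar4-oxy)-1,3-bis(trimethylsilyloxy)cyclohexa-1,3-diene, via monosilyl enone 13 (not isolated)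
Conditions: TMSOTf (2.5 equiv), Et3N (4 equiv), Et2O/toluene, 0 °C to rt, Ar; ammonium salt separated, used crude
Reagents that add atoms: trimethylsilyl trifluoromethanesulfonate, C[Si](C)(C)OS(=O)(=O)C(F)(F)F
Why: Soft enolisation and O-silylation; the enol is silylated to 13, whose remaining carbonyl is activated by the silyl triflate and deprotonated by the amine. Because 12 is symmetric, deprotonation at either ring methylene next to the oxygenated carbons gives the same diene.

Step 9
Reactants: 15 2,4,6-trimethoxyphenol
Product: 16 2-[(E)-1,2-dichloroethenyloxy]-1,3,5-trimethoxybenzene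
Conditions: trichloroethylene, K2CO3, DMF, 70 °C, N2
Reagents that add atoms: trichloroethylene, ClC=C(Cl)Cl
Why: Base-mediated anti addition of the phenoxide to dichloroacetylene, which forms only transiently from trichloroethylene in solution under nitrogen; this is the established entry to aryl 1,2-dichlorovinyl ethers and tolerates the di-ortho-substituted phenol.

Step 10
Reactants: 16 2-[(E)-1,2-dichloroethenyloxy]-1,3,5-trimethoxybenzene
Product: 19 methyl 3-(2,4,6-trimethoxyphenoxy)prop-2-ynoate, via chloroalkynyl ether 17 (not isolated), via lithium aryloxyacetylide 18 (not isolated)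
Conditions: n-BuLi (2.3 equiv), THF, −78 to −40 °C; then ClCO2Me, −78 °C to rt
Reagents that add atoms: methyl chloroformate, COC(Cl)=O
Why: Deprotonation and elimination give chloroalkyne 17, chlorine–lithium exchange gives acetylide 18, and C-acylation with the chloroformate gives the ynoate. This is the known ynol ether synthesis from dichlorovinyl ethers, and an aryl ynol ether has no beta hydrogen for retro-ene cleavage.

Step 11
Reactants: 14 2-(Ar4-oxy)-1,3-bis(trimethylsilyloxy)cyclohexa-1,3-diene; 19 methyl 3-(2,4,6-trimethoxyphenoxy)prop-2-ynoate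
Product: 21 methyl 3-(Ar4-oxy)-2,4-bis(trimethylsilyloxy)-6-(2,4,6-trimethoxyphenoxy)benzoate, via bicyclo[2.2.2]octadiene adduct 20 (not isolated)
Conditions: 19 (2.5 equiv), degassed o-xylene, sealed tube, 160 °C, Ar; concentrated and used crude
Reagents that add atoms: none
Why: Proposed new method: the closest known reaction type is the Alder–Rickert synthesis of resorcinol esters from 1,3-bis(silyloxy)cyclohexa-1,3-dienes and acetylenic esters; a 2-aryloxy diene and a 3-aryloxypropiolate have not been shown in it, and the reasoning is that both oxygen substituents perturb but do not reverse the frontier-orbital pattern of the parent reaction. The diene is a normal-demand partner whose two silyloxy groups both raise the HOMO coefficient at the CH terminus, while the ynoate, although its aryloxy donor raises the LUMO, keeps its largest LUMO coefficient on the oxygen-bearing beta carbon, as in conjugate additions to beta-alkoxy acrylates. An asynchronous concerted [4+2] addition should therefore join the CH terminus to the beta carbon and the silyloxy terminus to the ester carbon, giving adduct 20; sterics point the same way, since the bulky trimethoxyphenoxy-bearing carbon meets the unsubstituted terminus. Ring B is thus closed intermolecularly by two C–C bonds in a suprafacial six-electron cycloaddition, and at the reaction temperature 20 should lose its ethano bridge as ethene by retro-Diels–Alder reaction, an irreversible step driven by aromatisation. The two bridgehead stereocentres of racemic 20 are erased in that step, so no stereocontrol is needed. The only selectivity required is regiochemical (ring-A oxygen para to the ring-C oxygen); it rests on the matched 1,3-dioxygenation of the diene and the ester of the dienophile, and the wrong orientation would be recognisable because it leads to a 1,2,3,4-tetraoxygenated ring. The donor on the dienophile is expected to cost rate, which is answered by heat, an excess of the cheap ynoate and strictly neutral, anhydrous conditions that silyl enol ethers tolerate.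

Step 12
Reactants: 21 methyl 3-(Ar4-oxy)-2,4-bis(trimethylsilyloxy)-6-(2,4,6-trimethoxyphenoxy)benzoate
Product: 24 2-(Ar4-oxy)-5-(2,4,6-trimethoxyphenoxy)benzene-1,3-diol, via desilylated methyl ester 22 (not isolated), via free benzoic acid 23 (not isolated)
Conditions: KOH, 1,4-dioxane/H2O, reflux, Ar; then aq. HCl to pH 2, 60 °C
Reagents that add atoms: none
Why: Hydroxide removes the aryl silyl ethers and saponifies the ester; on acidification the acid, with oxygen at both ortho positions and the para position, should undergo ipso protonation and lose CO2. This hydrolysis–decarboxylation is standard for 2,4-dihydroxy-6-substituted benzoates, and the methyl and diaryl ethers are inert.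

Step 13
Reactants: 24 2-(Ar4-oxy)-5-(2,4,6-trimethoxyphenoxy)benzene-1,3-diol
Product: 25 target CNP0187343.0 (ring A 2,4,6-trihydroxyphenoxy, rings B to E 3,5-dihydroxy-1,4-phenylenedioxy, ring F 3,4,5-trihydroxyphenyl)
Conditions: BBr3 (excess), CH2Cl2, −78 °C to rt, Ar; MeOH then degassed H2O; reversed-phase or Sephadex LH-20 purification under Ar
Reagents that add atoms: none
Why: Lewis-acid cleavage of aryl methyl ethers by BBr3 (bromide attacks the methyl carbon of the boron-complexed ether). Diaryl ethers offer no carbon open to that attack and should survive, and the acidic oxygen-free work-up protects the polyphenol.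

## Compound list

1 | 5-iodo-1,2,3-trimethoxybenzene | COc1cc(I)cc(OC)c1OC | starting material
2 | 4-bromo-2,6-dimethoxyphenol | COc1cc(Br)cc(OC)c1O | starting material
3 | 5-(4-bromo-2,6-dimethoxyphenoxy)-1,2,3-trimethoxybenzene | Brc1cc(OC)c(Oc2cc(OC)c(OC)c(OC)c2)c(OC)c1 | intermediate
4 | 5-(4-iodo-2,6-dimethoxyphenoxy)-1,2,3-trimethoxybenzene | Ic1cc(OC)c(Oc2cc(OC)c(OC)c(OC)c2)c(OC)c1 | intermediate
5 | 5-[4-(4-bromo-2,6-dimethoxyphenoxy)-2,6-dimethoxyphenoxy]-1,2,3-trimethoxybenzene | Brc1cc(OC)c(Oc2cc(OC)c(Oc3cc(OC)c(OC)c(OC)c3)c(OC)c2)c(OC)c1 | intermediate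
6 | 4-hydroxy-3,5-dimethoxybenzaldehyde (syringaldehyde) | COc1cc(C=O)cc(OC)c1O | starting material
7 | 4-{3,5-dimethoxy-4-[3,5-dimethoxy-4-(3,4,5-trimethoxyphenoxy)phenoxy]phenoxy}-3,5-dimethoxybenzaldehyde | O=Cc1cc(OC)c(Oc2cc(OC)c(Oc3cc(OC)c(Oc4cc(OC)c(OC)c(OC)c4)c(OC)c3)c(OC)c2)c(OC)c1 | intermediate
8 | Ar4 formate (formate ester of 9) | O=COc1cc(OC)c(Oc2cc(OC)c(Oc3cc(OC)c(Oc4cc(OC)c(OC)c(OC)c4)c(OC)c3)c(OC)c2)c(OC)c1 | intermediate (not isolated)
9 | 4-{3,5-dimethoxy-4-[3,5-dimethoxy-4-(3,4,5-trimethoxyphenoxy)phenoxy]phenoxy}-3,5-dimethoxyphenol (Ar4–OH) | Oc1cc(OC)c(Oc2cc(OC)c(Oc3cc(OC)c(Oc4cc(OC)c(OC)c(OC)c4)c(OC)c3)c(OC)c2)c(OC)c1 | intermediate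
10 | cyclohexane-1,3-dione | O=C1CCCC(=O)C1 | starting material
11 | 2-diazocyclohexane-1,3-dione | [N-]=[N+]=C1C(=O)CCCC1=O | intermediate
12 | 2-(Ar4-oxy)cyclohexane-1,3-dione (mainly enol) | O=C1CCCC(=O)C1Oc1cc(OC)c(Oc2cc(OC)c(Oc3cc(OC)c(Oc4cc(OC)c(OC)c(OC)c4)c(OC)c3)c(OC)c2)c(OC)c1 | intermediate
13 | 2-(Ar4-oxy)-3-(trimethylsilyloxy)cyclohex-2-en-1-one | O=C1CCCC(O[Si](C)(C)C)=C1Oc1cc(OC)c(Oc2cc(OC)c(Oc3cc(OC)c(Oc4cc(OC)c(OC)c(OC)c4)c(OC)c3)c(OC)c2)c(OC)c1 | intermediate (not isolated)
14 | 2-(Ar4-oxy)-1,3-bis(trimethylsilyloxy)cyclohexa-1,3-diene | C[Si](C)(C)OC1=CCCC(O[Si](C)(C)C)=C1Oc1cc(OC)c(Oc2cc(OC)c(Oc3cc(OC)c(Oc4cc(OC)c(OC)c(OC)c4)c(OC)c3)c(OC)c2)c(OC)c1 | intermediate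
15 | 2,4,6-trimethoxyphenol | COc1cc(OC)c(O)c(OC)c1 | starting material
16 | 2-[(E)-1,2-dichloroethenyloxy]-1,3,5-trimethoxybenzene | COc1cc(OC)c(O/C(Cl)=C\Cl)c(OC)c1 | intermediate
17 | 2-(chloroethynyloxy)-1,3,5-trimethoxybenzene | COc1cc(OC)c(OC#CCl)c(OC)c1 | intermediate (not isolated)
18 | lithium (2,4,6-trimethoxyphenoxy)acetylide | COc1cc(OC)c(OC#C[Li])c(OC)c1 | intermediate (not isolated)
19 | methyl 3-(2,4,6-trimethoxyphenoxy)prop-2-ynoate | COC(=O)C#COc1c(OC)cc(OC)cc1OC | intermediate
20 | methyl 6-(Ar4-oxy)-1,5-bis(trimethylsilyloxy)-3-(2,4,6-trimethoxyphenoxy)bicyclo[2.2.2]octa-2,5-diene-2-carboxylate (racemic) | COC(=O)C1=C(Oc2c(OC)cc(OC)cc2OC)C2CCC1(O[Si](C)(C)C)C(Oc1cc(OC)c(Oc3cc(OC)c(Oc4cc(OC)c(Oc5cc(OC)c(OC)c(OC)c5)c(OC)c4)c(OC)c3)c(OC)c1)=C2O[Si](C)(C)C | intermediate (not isolated)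
21 | methyl 3-(Ar4-oxy)-2,4-bis(trimethylsilyloxy)-6-(2,4,6-trimethoxyphenoxy)benzoate | COC(=O)c1c(O[Si](C)(C)C)c(Oc2cc(OC)c(Oc3cc(OC)c(Oc4cc(OC)c(Oc5cc(OC)c(OC)c(OC)c5)c(OC)c4)c(OC)c3)c(OC)c2)c(O[Si](C)(C)C)cc1Oc1c(OC)cc(OC)cc1OC | intermediate
22 | methyl 3-(Ar4-oxy)-2,4-dihydroxy-6-(2,4,6-trimethoxyphenoxy)benzoate | COC(=O)c1c(O)c(Oc2cc(OC)c(Oc3cc(OC)c(Oc4cc(OC)c(Oc5cc(OC)c(OC)c(OC)c5)c(OC)c4)c(OC)c3)c(OC)c2)c(O)cc1Oc1c(OC)cc(OC)cc1OC | intermediate (not isolated)
23 | 3-(Ar4-oxy)-2,4-dihydroxy-6-(2,4,6-trimethoxyphenoxy)benzoic acid | OC(=O)c1c(O)c(Oc2cc(OC)c(Oc3cc(OC)c(Oc4cc(OC)c(Oc5cc(OC)c(OC)c(OC)c5)c(OC)c4)c(OC)c3)c(OC)c2)c(O)cc1Oc1c(OC)cc(OC)cc1OC | intermediate (not isolated)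
24 | 2-(Ar4-oxy)-5-(2,4,6-trimethoxyphenoxy)benzene-1,3-diol | Oc1cc(Oc2c(OC)cc(OC)cc2OC)cc(O)c1Oc1cc(OC)c(Oc2cc(OC)c(Oc3cc(OC)c(Oc4cc(OC)c(OC)c(OC)c4)c(OC)c3)c(OC)c2)c(OC)c1 | intermediate
25 | CNP0187343.0, the fully phenolic hexamer | Oc1cc(O)c(Oc2cc(O)c(Oc3cc(O)c(Oc4cc(O)c(Oc5cc(O)c(Oc6cc(O)c(O)c(O)c6)c(O)c5)c(O)c4)c(O)c3)c(O)c2)c(O)c1 | target

## Step count and least certain steps

Total step count: 13. Longest linear sequence: 10 steps (1, 2, 3, 4, 5, 7, 8, 11, 12, 13).

**Step 11 (key step, proposed new method).**
- What may go wrong: the push–pull ynoate may react too slowly, so that 1,5-hydrogen shift in the diene, desilylation by adventitious water, or a stepwise Michael-type addition without ring closure competes. Orientation opposite to that predicted is also possible, because the aryloxy donors on both partners weaken the polarisation on which the regiochemistry rests.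
- Fallback (known chemistry, from 5 to 25): the cycloaddition is abandoned and ring B and ring A are attached by the same copper chemistry as in steps 1 to 3. Halogen exchange on 5 (CuI, diamine, NaI) gives the trimer iodide F1. Ullmann coupling with 2 gives the tetramer bromide F2. A second exchange gives the tetramer iodide F3. Coupling with 2 gives the pentamer bromide F4. Coupling of F4 with 15, which carries no halide, gives the tetradecamethyl ether of the target F5. BBr3 demethylation of F5 as in step 13 gives 25.

**Step 7 (O–H insertion).**
- What may go wrong: the carbenoid may attack the four very electron-rich arene rings (aromatic C–H functionalisation or cycloaddition) in competition with the phenolic oxygen. The carbenoid may also undergo Wolff-type rearrangement at the temperature needed for this doubly stabilised diazo compound.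
- Fallback (from 9 to 12): Williamson alkylation of 9 with methyl 6-bromo-5-oxohexanoate (COC(=O)CCCC(=O)CBr; K2CO3, acetone) gives the keto ester methyl 6-(Ar4-oxy)-5-oxohexanoate F6. Dieckmann-type Claisen cyclisation of F6 (KOtBu, THF) can close only the six-membered ring and returns 12.

**Step 4 (coupling with syringaldehyde).**
- What may go wrong: the di-ortho-substituted phenoxide, made less nucleophilic by its para formyl group, may couple too slowly with the electron-rich bromide. Reduction of the C–Br bond or base-induced degradation of the aldehyde could then take over.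
- Fallback (from 5 to 7): bromine–lithium exchange on 5 (n-BuLi, −78 °C), then B(OiPr)3 and aqueous work-up, gives the trimer boronic acid F7. Oxidative Chan–Lam coupling of F7 with 6 under divalent copper (Cu(OAc)2, pyridine, 4 Å molecular sieves, CH2Cl2, air) at room temperature returns 7. The formyl group makes 6 less prone to phenol oxidation than a simple 2,6-dimethoxyphenol.

**Step 12 (hydrolysis and decarboxylation).**
- What may go wrong: saponification of the di-ortho-substituted, phenoxide-deactivated ester may stall. Prolonged hot alkali may lead to oxidative degradation of the resorcinol dianion if oxygen is not rigorously excluded.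
- Fallback (from 21 to 25): 21 is treated directly with excess BBr3, which cleaves the silyl ethers, all methyl ethers and the methyl ester, to give the ring-B carboxylic acid of the target F8. Warming F8 in degassed dilute aqueous acid should bring about protodecarboxylation to 25, so 24 is bypassed.

**Step 13 (global demethylation).**
- What may go wrong: demethylation may be incomplete at some of the twelve sites, leaving inseparable partially methylated material. The free polyphenol may oxidise during isolation.
- Fallback (from 24 to 25): demethylation with AlBr3 in ethanethiol (hard acid with soft nucleophile), followed directly by acetylation (Ac2O, pyridine), gives the tetradecaacetate of the target F9. F9 is stable and can be purified and checked for completeness. Acid-catalysed methanolysis (HCl in degassed MeOH) then releases 25 without any phenoxide stage.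

## Further compounds

F1 | step 11 | 5-[4-(4-iodo-2,6-dimethoxyphenoxy)-2,6-dimethoxyphenoxy]-1,2,3-trimethoxybenzene (trimer iodide) | Ic1cc(OC)c(Oc2cc(OC)c(Oc3cc(OC)c(OC)c(OC)c3)c(OC)c2)c(OC)c1
F2 | step 11 | tetramer bromide Ar4–Br | Brc1cc(OC)c(Oc2cc(OC)c(Oc3cc(OC)c(Oc4cc(OC)c(OC)c(OC)c4)c(OC)c3)c(OC)c2)c(OC)c1
F3 | step 11 | tetramer iodide Ar4–I | Ic1cc(OC)c(Oc2cc(OC)c(Oc3cc(OC)c(Oc4cc(OC)c(OC)c(OC)c4)c(OC)c3)c(OC)c2)c(OC)c1
F4 | step 11 | pentamer bromide, 5-bromo-1,3-dimethoxy-2-(Ar4-oxy)benzene | Brc1cc(OC)c(Oc2cc(OC)c(Oc3cc(OC)c(Oc4cc(OC)c(Oc5cc(OC)c(OC)c(OC)c5)c(OC)c4)c(OC)c3)c(OC)c2)c(OC)c1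
F5 | step 11 | tetradecamethyl ether of the target | COc1cc(OC)c(Oc2cc(OC)c(Oc3cc(OC)c(Oc4cc(OC)c(Oc5cc(OC)c(Oc6cc(OC)c(OC)c(OC)c6)c(OC)c5)c(OC)c4)c(OC)c3)c(OC)c2)c(OC)c1
F6 | step 7 | methyl 6-(Ar4-oxy)-5-oxohexanoate | COC(=O)CCCC(=O)COc1cc(OC)c(Oc2cc(OC)c(Oc3cc(OC)c(Oc4cc(OC)c(OC)c(OC)c4)c(OC)c3)c(OC)c2)c(OC)c1
F7 | step 4 | {4-[2,6-dimethoxy-4-(3,4,5-trimethoxyphenoxy)phenoxy]-3,5-dimethoxyphenyl}boronic acid (trimer boronic acid) | OB(O)c1cc(OC)c(Oc2cc(OC)c(Oc3cc(OC)c(OC)c(OC)c3)c(OC)c2)c(OC)c1
F8 | step 12 | ring-B carboxylic acid of the target (carboxyl on C6 of ring B) | OC(=O)c1c(O)c(Oc2cc(O)c(Oc3cc(O)c(Oc4cc(O)c(Oc5cc(O)c(O)c(O)c5)c(O)c4)c(O)c3)c(O)c2)c(O)cc1Oc1c(O)cc(O)cc1O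
F9 | step 13 | tetradecaacetate of the target | CC(=O)Oc1cc(OC(C)=O)c(Oc2cc(OC(C)=O)c(Oc3cc(OC(C)=O)c(Oc4cc(OC(C)=O)c(Oc5cc(OC(C)=O)c(Oc6cc(OC(C)=O)c(OC(C)=O)c(OC(C)=O)c6)c(OC(C)=O)c5)c(OC(C)=O)c4)c(OC(C)=O)c3)c(OC(C)=O)c2)c(OC(C)=O)c1
A1 | alternative 1 | 4-benzyloxy-2,6-dimethoxyphenol | COc1cc(OCc2ccccc2)cc(OC)c1O
A2 | alternative 1 | syringic acid (4-hydroxy-3,5-dimethoxybenzoic acid) | COc1cc(C(=O)O)cc(OC)c1O
A3 | alternative 1 | hexamer with benzyl ether on ring A, twelve methyl ethers, free phenol on ring F | COc1cc(OCc2ccccc2)cc(OC)c1Oc1cc(OC)c(Oc2cc(OC)c(Oc3cc(OC)c(Oc4cc(OC)c(Oc5cc(OC)c(O)c(OC)c5)c(OC)c4)c(OC)c3)c(OC)c2)c(OC)c1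
A4 | alternative 2 | 4-chloro-2,3-diisopropoxycyclobut-2-en-1-one (racemic) | CC(C)OC1=C(OC(C)C)C(Cl)C1=O
A5 | alternative 2 | tributyl[1-(aryloxy)ethenyl]stannane of the A-to-E pentamer | C=C(Oc1c(OC)cc(Oc2c(OC)cc(Oc3c(OC)cc(Oc4c(OC)cc(Oc5c(OC)cc(OC)cc5OC)cc4OC)cc3OC)cc2OC)cc1OC)[Sn](CCCC)(CCCC)CCCC
A6 | alternative 2 | hexamer with ring F as 3,4-diisopropyl ether 5-phenol | CC(C)Oc1cc(Oc2c(OC)cc(Oc3c(OC)cc(Oc4c(OC)cc(Oc5c(OC)cc(Oc6c(OC)cc(OC)cc6OC)cc5OC)cc4OC)cc3OC)cc2OC)cc(O)c1OC(C)C
A7 | alternative 3 | hexameric dodecaaldehyde bis(benzyl ether) | O=Cc1cc(OCc2ccccc2)cc(C=O)c1Oc1cc(C=O)c(Oc2cc(C=O)c(Oc3cc(C=O)c(Oc4cc(C=O)c(Oc5cc(C=O)c(OCc6ccccc6)c(C=O)c5)c(C=O)c4)c(C=O)c3)c(C=O)c2)c(C=O)c1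
A8 | alternative 3 | dodecaformate of the target bis(benzyl ether) | O=COc1cc(OCc2ccccc2)cc(OC=O)c1Oc1cc(OC=O)c(Oc2cc(OC=O)c(Oc3cc(OC=O)c(Oc4cc(OC=O)c(Oc5cc(OC=O)c(OCc6ccccc6)c(OC=O)c5)c(OC=O)c4)c(OC=O)c3)c(OC=O)c2)c(OC=O)c1
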